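**Retrosynthetic overview** (lignan numbering: ring O–C7(aryl)–C8–C8′(benzyl)–C9′H2; C9 is the exocyclic CH2 that carries the coumarate)
1. The target comes from its tris-TIPS ether by global desilylation; the ring C9′H2 comes from a lactone C9′=O (DIBAL-H, then Et3SiH/BF3·OEt2).
2. Key disconnection C8–C9: Giese addition of the (coumaroyloxy)methyl radical, generated from the iodomethyl ester of TIPS-protected p-coumaric acid, to C8 of a (5R)-5-aryl-3-benzylbutenolide.
3. Enabling feature: in the five-membered ring O–C7–C8–C8′–C9′, C8 is linked through C8′ to the only ring CH2 next to oxygen. Raising C9′ to C=O and desaturating C8=C8′ makes C8 the β-carbon of a butenolide, and the aryl-bearing C7 next to it directs both new stereocentres (C8, C8′).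
4. Only ring formation: ring-closing metathesis of the (R)-1-arylallyl 2-benzylacrylate gives the butenolide, which is carried through and ends as the oxolane.
5. The (R)-allylic alcohol comes from vanillin (vinyl Grignard, lipase resolution), the 2-benzylacrylic acid from the same aldehyde via Meldrum's acid, and the iodomethyl ester from p-coumaric acid.

Key step: step 12

Remark: the target is taken as the (2R,3S,4S)-oxolane (7R,8S,8′S; 2-aryl/3-CH2O trans, 3-CH2O/4-benzyl cis), as the SMILES specifies; all three phenols are carried as triisopropylsilyl (TIPS) ethers.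

**Route**

Step 1
Reactants: 1 vanillin; 2 triisopropylsilyl chloride
Product: 3 3-methoxy-4-(triisopropylsilyloxy)benzaldehyde
Conditions: imidazole, DMF, rt
Reagents that add atoms: triisopropylsilyl chloride, CC(C)[Si](Cl)(C(C)C)C(C)C
Why: Imidazole-promoted O-silylation of the phenol; the bulky TIPS ether should survive the Grignard, hydroxide, hydride and Lewis-acid steps and leave with fluoride at the end.

Step 2
Reactants: 3 3-methoxy-4-(triisopropylsilyloxy)benzaldehyde; 4 vinylmagnesium bromide; 5 acetic anhydride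
Product: 7 rac-1-[3-methoxy-4-(triisopropylsilyloxy)phenyl]prop-2-en-1-yl acetate, via bromomagnesium alkoxide 6 (not isolated)
Conditions: vinylMgBr, THF, −78 to 0 °C; then Ac2O, 0 °C to rt
Reagents that add atoms: vinylmagnesium bromide, C=C[Mg]Br; acetic anhydride, CC(=O)OC(C)=O
Why: Grignard 1,2-addition to the aldehyde followed by O-acylation of the magnesium alkoxide in the same flask; the new stereocentre is formed racemic and is resolved in step 3.

Step 3
Reactants: 7 rac-1-[3-methoxy-4-(triisopropylsilyloxy)phenyl]prop-2-en-1-yl acetate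
Product: 8 (1R)-1-[3-methoxy-4-(triisopropylsilyloxy)phenyl]prop-2-en-1-ol
Conditions: immobilised Candida antarctica lipase B, n-BuOH, MTBE, 35 °C, stopped near half conversion; chromatography
Reagents that add atoms: none
Why: Lipase-catalysed kinetic resolution by enantioselective alcoholysis; by the empirical size rule for secondary alcohols (aryl large, vinyl medium) the enzyme should deacylate the (R)-acetate, which sets C7 of the target, and the unreacted (S)-acetate is separated.

Step 4
Reactants: 3 3-methoxy-4-(triisopropylsilyloxy)benzaldehyde; 9 Meldrum's acid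
Product: 11 5-{[3-methoxy-4-(triisopropylsilyloxy)phenyl]methyl}-2,2-dimethyl-1,3-dioxane-4,6-dione, via arylidene Meldrum's acid 10 (not isolated)
Conditions: Hantzsch ester, L-proline (cat.), EtOH, rt
Reagents that add atoms: Meldrum's acid, CC1(C)OC(=O)CC(=O)O1
Why: Knoevenagel condensation followed by transfer hydrogenation of the arylidene by the Hantzsch ester (organocatalytic reductive alkylation) should give the mono-benzylated Meldrum's acid without dialkylation.

Step 5
Reactants: 11 5-{[3-methoxy-4-(triisopropylsilyloxy)phenyl]methyl}-2,2-dimethyl-1,3-dioxane-4,6-dione; 12 Eschenmoser's salt; 13 methanol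
Product: 15 methyl 2-{[3-methoxy-4-(triisopropylsilyloxy)phenyl]methyl}prop-2-enoate, via Mannich base 14 (not isolated)
Conditions: CH2=NMe2+ I−, MeOH, 65 °C
Reagents that add atoms: Eschenmoser's salt, C=[N+](C)C.[I-]; methanol, CO
Why: Mannich reaction at C5, methanolysis of the dioxanedione and decarboxylative β-elimination of dimethylamine should deliver the α-methylene ester.

Step 6
Reactants: 15 methyl 2-{[3-methoxy-4-(triisopropylsilyloxy)phenyl]methyl}prop-2-enoate; 16 lithium hydroxide
Product: 17 2-{[3-methoxy-4-(triisopropylsilyloxy)phenyl]methyl}prop-2-enoic acid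
Conditions: LiOH, THF/H2O, 0 °C to rt; then 1 M HCl to pH 3
Reagents that add atoms: lithium hydroxide, [Li+].[OH-]
Why: Saponification of the unhindered methyl ester under conditions at which the hindered aryl TIPS ether should survive.

Step 7
Reactants: 8 (1R)-1-[3-methoxy-4-(triisopropylsilyloxy)phenyl]prop-2-en-1-ol; 17 2-{[3-methoxy-4-(triisopropylsilyloxy)phenyl]methyl}prop-2-enoic acid
Product: 18 (1R)-1-[3-methoxy-4-(triisopropylsilyloxy)phenyl]prop-2-en-1-yl 2-{[3-methoxy-4-(triisopropylsilyloxy)phenyl]methyl}prop-2-enoate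
Conditions: DIC, DMAP (cat.), CH2Cl2, 0 °C to rt
Reagents that add atoms: none
Why: Steglich esterification; the carbinol C–O bond is not broken, so the (R)-configuration is retained.

Step 8
Reactants: 18 (1R)-1-[3-methoxy-4-(triisopropylsilyloxy)phenyl]prop-2-en-1-yl 2-{[3-methoxy-4-(triisopropylsilyloxy)phenyl]methyl}prop-2-enoate
Product: 19 (5R)-5-[3-methoxy-4-(triisopropylsilyloxy)phenyl]-3-{[3-methoxy-4-(triisopropylsilyloxy)phenyl]methyl}furan-2(5H)-one
Conditions: Hoveyda–Grubbs II (5 mol %), 1,4-benzoquinone (10 mol %), toluene (5 mM), 80 °C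
Reagents that add atoms: none
Why: Ring-closing metathesis of the vinyl group onto the 1,1-disubstituted acrylate with loss of ethylene closes the butenolide; C7 is not involved and the neutral medium should avoid racemisation through the 2-hydroxyfuran tautomer.

Step 9
Reactants: 20 p-coumaric acid; 2 triisopropylsilyl chloride
Product: 22 (2E)-3-[4-(triisopropylsilyloxy)phenyl]prop-2-enoic acid, via bis-silylated silyl ester 21 (not isolated)
Conditions: TIPSCl (2.2 equiv), imidazole, DMF, rt; then AcOH/THF/H2O, rt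
Reagents that add atoms: triisopropylsilyl chloride, CC(C)[Si](Cl)(C(C)C)C(C)C
Why: Exhaustive silylation followed by selective hydrolysis of the labile silyl ester leaves the aryl TIPS ether in place.

Step 10
Reactants: 22 (2E)-3-[4-(triisopropylsilyloxy)phenyl]prop-2-enoic acid; 23 chloromethyl chlorosulfate
Product: 24 chloromethyl (2E)-3-[4-(triisopropylsilyloxy)phenyl]prop-2-enoate
Conditions: ClCH2OSO2Cl, NaHCO3, n-Bu4NHSO4 (cat.), CH2Cl2/H2O, 0 °C to rt
Reagents that add atoms: chloromethyl chlorosulfate, ClCOS(=O)(=O)Cl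
Why: Phase-transfer O-alkylation of the carboxylate, with SN2 displacement of chlorosulfate in preference to chloride, is the standard entry to chloromethyl esters.

Step 11
Reactants: 24 chloromethyl (2E)-3-[4-(triisopropylsilyloxy)phenyl]prop-2-enoate; 25 sodium iodide
Product: 26 iodomethyl (2E)-3-[4-(triisopropylsilyloxy)phenyl]prop-2-enoate
Conditions: NaI, acetone, rt, dark; used at once
Reagents that add atoms: sodium iodide, [Na+].[I-]
Why: Finkelstein halide exchange, driven by precipitation of sodium chloride.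

Step 12
Reactants: 19 (5R)-5-[3-methoxy-4-(triisopropylsilyloxy)phenyl]-3-{[3-methoxy-4-(triisopropylsilyloxy)phenyl]methyl}furan-2(5H)-one; 26 iodomethyl (2E)-3-[4-(triisopropylsilyloxy)phenyl]prop-2-enoate
Product: 27 [(2R,3S,4S)-2-[3-methoxy-4-(triisopropylsilyloxy)phenyl]-4-{[3-methoxy-4-(triisopropylsilyloxy)phenyl]methyl}-5-oxooxolan-3-yl]methyl (2E)-3-[4-(triisopropylsilyloxy)phenyl]prop-2-enoate
Conditions: 26 (2 equiv), (TMS)3SiH (syringe pump), Et3B/air (cat.), toluene, 0 °C
Reagents that add atoms: none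
Why: Et3B/O2 generates (TMS)3Si•, which abstracts iodine from 26; the nucleophilic (acyloxy)methyl radical adds to the β-carbon C8 of the electron-poor butenolide, and the resulting tertiary α-lactone radical at C8′ abstracts hydrogen from (TMS)3SiH to carry the chain. The closest known reaction type is the tin-free Giese addition of iodide-derived α-oxygenated alkyl radicals (iodomethyl esters as hydroxymethyl-radical equivalents) to γ-substituted butenolides; no ring is closed, the five-membered ring being carried intact. C8 is set by attack anti to the aryl group on the adjacent C7 (2,3-trans), and C8′ by hydrogen delivery from the bulky silane anti to the newly installed C8 substituent, which should place benzyl and acyloxymethyl cis under kinetic control (the usual anti attack on vicinally substituted cyclic radicals). The step needs selectivity for the butenolide over the cinnamate C=C of 26 and for addition over simple reduction; the strained endocyclic enoate with an unsubstituted β-CH should react faster than the acyclic β-aryl enoate, excess 26 with slow silane addition favours addition, and the neutral medium protects the racemisation-prone C7–H of 19 and the epimerisable cis-lactone.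

Step 13
Reactants: 27 [(2R,3S,4S)-2-[3-methoxy-4-(triisopropylsilyloxy)phenyl]-4-{[3-methoxy-4-(triisopropylsilyloxy)phenyl]methyl}-5-oxooxolan-3-yl]methyl (2E)-3-[4-(triisopropylsilyloxy)phenyl]prop-2-enoate
Product: 28 [(2R,3S,4S,5RS)-5-hydroxy-2-[3-methoxy-4-(triisopropylsilyloxy)phenyl]-4-{[3-methoxy-4-(triisopropylsilyloxy)phenyl]methyl}oxolan-3-yl]methyl (2E)-3-[4-(triisopropylsilyloxy)phenyl]prop-2-enoate
Conditions: DIBAL-H (1.1 equiv), CH2Cl2, −78 °C; MeOH, then aq. Rochelle salt
Reagents that add atoms: none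
Why: Partial reduction of the γ-lactone to a stable aluminium lactolate at −78 °C should be faster than attack on the acyclic, conjugated and donor-deactivated cinnamate ester; C8′ is not enolised under these conditions.

Step 14
Reactants: 28 [(2R,3S,4S,5RS)-5-hydroxy-2-[3-methoxy-4-(triisopropylsilyloxy)phenyl]-4-{[3-methoxy-4-(triisopropylsilyloxy)phenyl]methyl}oxolan-3-yl]methyl (2E)-3-[4-(triisopropylsilyloxy)phenyl]prop-2-enoate
Product: 29 [(2R,3S,4S)-2-[3-methoxy-4-(triisopropylsilyloxy)phenyl]-4-{[3-methoxy-4-(triisopropylsilyloxy)phenyl]methyl}oxolan-3-yl]methyl (2E)-3-[4-(triisopropylsilyloxy)phenyl]prop-2-enoate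
Conditions: Et3SiH (3 equiv), BF3·OEt2 (1.5 equiv), CH2Cl2, −78 °C; aq. NaHCO3
Reagents that add atoms: none
Why: Ionic hydrogenation of the lactol (BF3-promoted oxocarbenium ion at C9′, hydride transfer from Et3SiH) removes the anomeric hydroxyl; no stereocentre is created and C7, C8 and C8′ are not involved.

Step 15
Reactants: 29 [(2R,3S,4S)-2-[3-methoxy-4-(triisopropylsilyloxy)phenyl]-4-{[3-methoxy-4-(triisopropylsilyloxy)phenyl]methyl}oxolan-3-yl]methyl (2E)-3-[4-(triisopropylsilyloxy)phenyl]prop-2-enoate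
Product: 30 lariciresinol p-coumarate, [(2R,3S,4S)-2-(4-hydroxy-3-methoxyphenyl)-4-[(4-hydroxy-3-methoxyphenyl)methyl]oxolan-3-yl]methyl (2E)-3-(4-hydroxyphenyl)prop-2-enoate
Conditions: TBAF (3.6 equiv), AcOH (3.6 equiv), THF, 0 °C
Reagents that add atoms: none
Why: Fluoride cleavage of the three aryl silyl ethers, buffered with acetic acid so that the cinnamate ester, the (E)-alkene and the acid-sensitive benzylic ether are exposed neither to free phenoxide nor to acid.

**Compound list**

1 | vanillin (4-hydroxy-3-methoxybenzaldehyde) | COc1cc(C=O)ccc1O | starting material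
2 | triisopropylsilyl chloride | CC(C)[Si](Cl)(C(C)C)C(C)C | starting material
3 | 3-methoxy-4-(triisopropylsilyloxy)benzaldehyde | COc1cc(C=O)ccc1O[Si](C(C)C)(C(C)C)C(C)C | intermediate
4 | vinylmagnesium bromide | C=C[Mg]Br | starting material
5 | acetic anhydride | CC(=O)OC(C)=O | starting material
6 | bromomagnesium 1-[3-methoxy-4-(triisopropylsilyloxy)phenyl]prop-2-en-1-olate (racemic) | C=CC(O[Mg]Br)c1ccc(O[Si](C(C)C)(C(C)C)C(C)C)c(OC)c1 | intermediate
7 | rac-1-[3-methoxy-4-(triisopropylsilyloxy)phenyl]prop-2-en-1-yl acetate | C=CC(OC(C)=O)c1ccc(O[Si](C(C)C)(C(C)C)C(C)C)c(OC)c1 | intermediate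
8 | (1R)-1-[3-methoxy-4-(triisopropylsilyloxy)phenyl]prop-2-en-1-ol | C=C[C@@H](O)c1ccc(O[Si](C(C)C)(C(C)C)C(C)C)c(OC)c1 | intermediate
9 | Meldrum's acid (2,2-dimethyl-1,3-dioxane-4,6-dione) | CC1(C)OC(=O)CC(=O)O1 | starting material
10 | 5-{[3-methoxy-4-(triisopropylsilyloxy)phenyl]methylidene}-2,2-dimethyl-1,3-dioxane-4,6-dione | COc1cc(C=C2C(=O)OC(C)(C)OC2=O)ccc1O[Si](C(C)C)(C(C)C)C(C)C | intermediate
11 | 5-{[3-methoxy-4-(triisopropylsilyloxy)phenyl]methyl}-2,2-dimethyl-1,3-dioxane-4,6-dione | COc1cc(CC2C(=O)OC(C)(C)OC2=O)ccc1O[Si](C(C)C)(C(C)C)C(C)C | intermediate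
12 | Eschenmoser's salt (N,N-dimethylmethyleneiminium iodide) | C=[N+](C)C.[I-] | starting material
13 | methanol | CO | starting material
14 | 5-[(dimethylamino)methyl]-5-{[3-methoxy-4-(triisopropylsilyloxy)phenyl]methyl}-2,2-dimethyl-1,3-dioxane-4,6-dione | COc1cc(CC2(CN(C)C)C(=O)OC(C)(C)OC2=O)ccc1O[Si](C(C)C)(C(C)C)C(C)C | intermediate
15 | methyl 2-{[3-methoxy-4-(triisopropylsilyloxy)phenyl]methyl}prop-2-enoate | COC(=O)C(=C)Cc1ccc(O[Si](C(C)C)(C(C)C)C(C)C)c(OC)c1 | intermediate
16 | lithium hydroxide | [Li+].[OH-] | starting material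
17 | 2-{[3-methoxy-4-(triisopropylsilyloxy)phenyl]methyl}prop-2-enoic acid | OC(=O)C(=C)Cc1ccc(O[Si](C(C)C)(C(C)C)C(C)C)c(OC)c1 | intermediate
18 | (1R)-1-[3-methoxy-4-(triisopropylsilyloxy)phenyl]prop-2-en-1-yl 2-{[3-methoxy-4-(triisopropylsilyloxy)phenyl]methyl}prop-2-enoate | C=C[C@@H](OC(=O)C(=C)Cc1ccc(O[Si](C(C)C)(C(C)C)C(C)C)c(OC)c1)c1ccc(O[Si](C(C)C)(C(C)C)C(C)C)c(OC)c1 | intermediate
19 | (5R)-5-[3-methoxy-4-(triisopropylsilyloxy)phenyl]-3-{[3-methoxy-4-(triisopropylsilyloxy)phenyl]methyl}furan-2(5H)-one | O=C1O[C@@H](c2ccc(O[Si](C(C)C)(C(C)C)C(C)C)c(OC)c2)C=C1Cc1ccc(O[Si](C(C)C)(C(C)C)C(C)C)c(OC)c1 | intermediate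
20 | p-coumaric acid ((2E)-3-(4-hydroxyphenyl)prop-2-enoic acid) | OC(=O)/C=C/c1ccc(O)cc1 | starting material
21 | triisopropylsilyl (2E)-3-[4-(triisopropylsilyloxy)phenyl]prop-2-enoate | CC(C)[Si](OC(=O)/C=C/c1ccc(O[Si](C(C)C)(C(C)C)C(C)C)cc1)(C(C)C)C(C)C | intermediate
22 | (2E)-3-[4-(triisopropylsilyloxy)phenyl]prop-2-enoic acid | OC(=O)/C=C/c1ccc(O[Si](C(C)C)(C(C)C)C(C)C)cc1 | intermediate
23 | chloromethyl chlorosulfate | ClCOS(=O)(=O)Cl | starting material
24 | chloromethyl (2E)-3-[4-(triisopropylsilyloxy)phenyl]prop-2-enoate | ClCOC(=O)/C=C/c1ccc(O[Si](C(C)C)(C(C)C)C(C)C)cc1 | intermediate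
25 | sodium iodide | [Na+].[I-] | starting material
26 | iodomethyl (2E)-3-[4-(triisopropylsilyloxy)phenyl]prop-2-enoate | ICOC(=O)/C=C/c1ccc(O[Si](C(C)C)(C(C)C)C(C)C)cc1 | intermediate
27 | [(2R,3S,4S)-2-[3-methoxy-4-(triisopropylsilyloxy)phenyl]-4-{[3-methoxy-4-(triisopropylsilyloxy)phenyl]methyl}-5-oxooxolan-3-yl]methyl (2E)-3-[4-(triisopropylsilyloxy)phenyl]prop-2-enoate | COc1cc(C[C@@H]2C(=O)O[C@@H](c3ccc(O[Si](C(C)C)(C(C)C)C(C)C)c(OC)c3)[C@@H]2COC(=O)/C=C/c2ccc(O[Si](C(C)C)(C(C)C)C(C)C)cc2)ccc1O[Si](C(C)C)(C(C)C)C(C)C | intermediate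
28 | [(2R,3S,4S,5RS)-5-hydroxy-2-[3-methoxy-4-(triisopropylsilyloxy)phenyl]-4-{[3-methoxy-4-(triisopropylsilyloxy)phenyl]methyl}oxolan-3-yl]methyl (2E)-3-[4-(triisopropylsilyloxy)phenyl]prop-2-enoate (anomeric mixture) | COc1cc(C[C@@H]2C(O)O[C@@H](c3ccc(O[Si](C(C)C)(C(C)C)C(C)C)c(OC)c3)[C@@H]2COC(=O)/C=C/c2ccc(O[Si](C(C)C)(C(C)C)C(C)C)cc2)ccc1O[Si](C(C)C)(C(C)C)C(C)C | intermediate
29 | [(2R,3S,4S)-2-[3-methoxy-4-(triisopropylsilyloxy)phenyl]-4-{[3-methoxy-4-(triisopropylsilyloxy)phenyl]methyl}oxolan-3-yl]methyl (2E)-3-[4-(triisopropylsilyloxy)phenyl]prop-2-enoate | COc1cc(C[C@@H]2CO[C@@H](c3ccc(O[Si](C(C)C)(C(C)C)C(C)C)c(OC)c3)[C@@H]2COC(=O)/C=C/c2ccc(O[Si](C(C)C)(C(C)C)C(C)C)cc2)ccc1O[Si](C(C)C)(C(C)C)C(C)C | intermediate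
30 | lariciresinol p-coumarate, [(2R,3S,4S)-2-(4-hydroxy-3-methoxyphenyl)-4-[(4-hydroxy-3-methoxyphenyl)methyl]oxolan-3-yl]methyl (2E)-3-(4-hydroxyphenyl)prop-2-enoate | COc1cc(C[C@@H]2CO[C@@H](c3ccc(O)c(OC)c3)[C@@H]2COC(=O)/C=C/c2ccc(O)cc2)ccc1O | target

**Step count and risks**

Total step count: 15. Longest linear sequence: 10 steps (1, 4, 5, 6, 7, 8, 12, 13, 14, 15).

Steps most likely to fail:

Step 12. What may go wrong: addition of the (acyloxy)methyl radical to the trisubstituted butenolide may be slower than its reduction by the silane or its addition to the cinnamate C=C of a second molecule of 26, and the hydrogen-atom transfer at C8′ may discriminate the two faces incompletely. The fallback is a reductive decarboxylative radical–polar coupling, in which no hydrogen-atom donor is present during the addition and C8′ is set by protonation of a metal enolate. It sets out from acid 22 and butenolide 19. O-Alkylation of 22 with tert-butyl bromoacetate (K2CO3, DMF) should give tert-butyl 2-({(2E)-3-[4-(triisopropylsilyloxy)phenyl]prop-2-enoyl}oxy)acetate F1. Acidolysis (TFA, CH2Cl2, 0 °C) should give the (acyloxy)acetic acid F2, and coupling with N-hydroxyphthalimide (DIC, cat. DMAP) the redox-active N-(acyloxy)phthalimide ester F3. F3 and 19 are then combined under nickel-catalysed, zinc-mediated decarboxylative conjugate addition (Zn, Ni(ClO4)2·6H2O cat., LiCl, MeCN, rt); protonation of the enolate anti to the C8 substituent is expected, and the route is rejoined at lactone 27.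

Step 13. What may go wrong: hydride delivery to the cinnamate carbonyl may compete with lactone reduction, so that the acyl group is partly lost or over-reduced. In the fallback the ester is given up deliberately and reinstated once the ring is at the ether level. It sets out from 27. Excess DIBAL-H (4 equiv, CH2Cl2, −78 °C) should give the hydroxymethyl lactol F4, with the cinnamyl alcohol fragment discarded. Et3SiH/BF3·OEt2 (−78 °C) should then give the primary alcohol F5; any bicyclic acetal formed reversibly from the C9 hydroxyl would be reduced through the same oxocarbenium ion. Steglich acylation of F5 with acid 22 (DIC, DMAP, CH2Cl2) rejoins the route at 29.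

Step 14. What may go wrong: the Lewis acid may ionise the electron-rich benzylic C7–O bond (ring opening, epimerisation at C7 or Friedel–Crafts closure onto the other arene), or the oxocarbenium ion may lose the C8′ proton and scramble that centre. The fallback closes the ring by a neutral C–O bond formation at C9′ instead of an ionic reduction. It sets out from lactol 28. NaBH4 (MeOH/THF, 0 °C) should reduce the open hydroxy-aldehyde form to the 1,4-diol F6. Mitsunobu cyclodehydration (PPh3, DIAD, THF, 0 °C) then activates the primary C9′ hydroxyl, which is displaced by the C7 hydroxyl with retention at C7 because its C–O bond is not broken; the route is rejoined at 29.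

**Further compounds**

F1 | step 12 | tert-butyl 2-({(2E)-3-[4-(triisopropylsilyloxy)phenyl]prop-2-enoyl}oxy)acetate | CC(C)(C)OC(=O)COC(=O)/C=C/c1ccc(O[Si](C(C)C)(C(C)C)C(C)C)cc1
F2 | step 12 | 2-({(2E)-3-[4-(triisopropylsilyloxy)phenyl]prop-2-enoyl}oxy)acetic acid | OC(=O)COC(=O)/C=C/c1ccc(O[Si](C(C)C)(C(C)C)C(C)C)cc1
F3 | step 12 | 1,3-dioxoisoindolin-2-yl 2-({(2E)-3-[4-(triisopropylsilyloxy)phenyl]prop-2-enoyl}oxy)acetate | O=C(COC(=O)/C=C/c1ccc(O[Si](C(C)C)(C(C)C)C(C)C)cc1)ON1C(=O)c2ccccc2C1=O
F4 | step 13 | (3S,4S,5R)-4-(hydroxymethyl)-5-[3-methoxy-4-(triisopropylsilyloxy)phenyl]-3-{[3-methoxy-4-(triisopropylsilyloxy)phenyl]methyl}oxolan-2-ol (anomeric mixture) | COc1cc(C[C@@H]2C(O)O[C@@H](c3ccc(O[Si](C(C)C)(C(C)C)C(C)C)c(OC)c3)[C@@H]2CO)ccc1O[Si](C(C)C)(C(C)C)C(C)C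
F5 | step 13 | [(2R,3S,4S)-2-[3-methoxy-4-(triisopropylsilyloxy)phenyl]-4-{[3-methoxy-4-(triisopropylsilyloxy)phenyl]methyl}oxolan-3-yl]methanol | COc1cc(C[C@@H]2CO[C@@H](c3ccc(O[Si](C(C)C)(C(C)C)C(C)C)c(OC)c3)[C@@H]2CO)ccc1O[Si](C(C)C)(C(C)C)C(C)C
F6 | step 14 | (2S,3S)-4-hydroxy-2-{(R)-hydroxy[3-methoxy-4-(triisopropylsilyloxy)phenyl]methyl}-3-{[3-methoxy-4-(triisopropylsilyloxy)phenyl]methyl}butyl (2E)-3-[4-(triisopropylsilyloxy)phenyl]prop-2-enoate | COc1cc(C[C@H](CO)[C@@H](COC(=O)/C=C/c2ccc(O[Si](C(C)C)(C(C)C)C(C)C)cc2)[C@@H](O)c2ccc(O[Si](C(C)C)(C(C)C)C(C)C)c(OC)c2)ccc1O[Si](C(C)C)(C(C)C)C(C)C
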